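**Retrosynthetic overview**

1. The target has one ring, a 2,3-dihydro-4H-pyran-4-one: O1, C2 (R stereocentre carrying the (14Z)-tricos-14-enyl chain), C3H2, C4 (C=O), C5H=C6(CH3). It is closed last, by acid cyclodehydration (O1–C6 bond) of a δ-hydroxy-β-diketone whose C4 and C6 carbonyls arrive masked as a 1,3-dithiane and a dioxolane.
2. The plan rests on one feature of this ring: C4 is a carbonyl carbon, and C3, traced back from the oxygen on C2, is the terminal CH2 of a 1,2-epoxide. Both are natural electrophiles, so the C3–C4 bond needs polarity reversal at C4.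
3. Key disconnection C3–C4: a 2-lithio-1,3-dithiane (C4 acyl anion that already carries C5 and the ketal-protected C6 with its methyl) plus (2R)-2-[(14Z)-tricos-14-enyl]oxirane.
4. Epoxide: erucyl alcohol → bromide → Grignard reagent, CuI-catalysed opening of (R)-epichlorohydrin, NaOH closure; the stereocentre and the Z alkene are both bought. Dithiane: but-3-yn-2-one plus propane-1,3-dithiol, then ethylene glycol.

Key step: step 6

Assumption: ring atoms are numbered O1, C2, C3, C4 (C=O), C5, C6 (C–CH3) throughout; the SMILES encodes 2R and 14Z in the side chain, and commercial erucyl alcohol and (R)-epichlorohydrin are taken to be of high Z and enantiomeric purity.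

**Route**

Step 1
Reactants: 1 (13Z)-docos-13-en-1-ol (erucyl alcohol)
Product: 2 (13Z)-1-bromodocos-13-ene
Conditions: CBr4, PPh3, CH2Cl2, 0 °C → rt
Reagents that add atoms: carbon tetrabromide, BrC(Br)(Br)Br
Why: Appel reaction: bromide displaces the alkoxyphosphonium group at the primary carbon under neutral conditions that leave the isolated Z alkene untouched.

Step 2
Reactants: 2 (13Z)-1-bromodocos-13-ene; 3 (R)-epichlorohydrin
Product: 5 (2R,16Z)-1-chloropentacos-16-en-2-ol, via erucylmagnesium bromide 4 (not isolated)
Conditions: Mg, THF, 45 °C; then CuI (10 mol %), 3, THF, −40 → −20 °C; 1 M HCl work-up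
Reagents that add atoms: none
Why: Magnesium insertion gives the primary Grignard reagent 4, which under CuI catalysis opens the oxirane of 3 at its unsubstituted CH2 (copper-catalysed Grignard opening of an epoxide) rather than displacing chloride, so no bond to the stereocentre is touched and the unchanged ranking O > CH2Cl > chain CH2 keeps the descriptor R in 5.

Step 3
Reactants: 5 (2R,16Z)-1-chloropentacos-16-en-2-ol
Product: 6 (2R)-2-[(14Z)-tricos-14-en-1-yl]oxirane
Conditions: NaOH (powdered), Et2O/THF, rt
Reagents that add atoms: none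
Why: Intramolecular Williamson etherification: the alkoxide displaces chloride at the primary carbon (3-exo-tet), which leaves the stereocentre untouched and should give the R epoxide.

Step 4
Reactants: 7 but-3-yn-2-one; 8 propane-1,3-dithiol
Product: 9 1-(1,3-dithian-2-yl)propan-2-one
Conditions: NaOMe (0.2 equiv), MeOH/CH2Cl2, −10 °C → rt, slow addition of 7
Reagents that add atoms: none
Why: Base-catalysed double thia-Michael addition: the thiolate adds to the alkyne terminus of the ynone and the second thiol closes the dithiane by 6-exo-trig addition to the β-thio enone, so both sulfur atoms end on the former alkyne CH, and slow addition of 7 should favour the 1:1 adduct.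

Step 5
Reactants: 9 1-(1,3-dithian-2-yl)propan-2-one
Product: 10 2-[(2-methyl-1,3-dioxolan-2-yl)methyl]-1,3-dithiane
Conditions: ethylene glycol, TsOH·H2O (cat.), benzene, reflux, Dean–Stark
Reagents that add atoms: ethylene glycol, OCCO
Why: Acid-catalysed ketalisation driven by azeotropic removal of water; the dithiane is stable to TsOH, and masking the ketone is what allows metalation at the dithiane carbon in step 6 instead of enolate formation.

Step 6
Reactants: 10 2-[(2-methyl-1,3-dioxolan-2-yl)methyl]-1,3-dithiane (1.3 equiv); 6 (2R)-2-[(14Z)-tricos-14-en-1-yl]oxirane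
Product: 12 (2R,16Z)-1-{2-[(2-methyl-1,3-dioxolan-2-yl)methyl]-1,3-dithian-2-yl}pentacos-16-en-2-ol, via lithiated dithiane 11 (not isolated)
Conditions: n-BuLi, THF, −30 → −20 °C; HMPA, then 6, −78 → −20 °C; H2O quench
Reagents that add atoms: none
Why: n-BuLi removes the proton on the dithiane carbon of 10, the only one acidified by two sulfur atoms now that the ketone is locked as the dioxolane, and the sulfur-stabilised carbanion 11, a masked C4 acyl anion, attacks the unsubstituted CH2 of epoxide 6 in an SN2 opening that forms the C3–C4 bond and leaves the C2 alkoxide. The closest known reaction type is the Corey–Seebach alkylation of 2-alkyl-2-lithio-1,3-dithianes with terminal epoxides, in which HMPA loosens the lithium ion pair and speeds the opening. No ring of the target closes here; the pyranone ring is left for step 8. No stereocentre is created: C2 comes from (R)-epichlorohydrin and keeps its configuration because no bond to it is made or broken. The selectivity needed is attack at the terminal epoxide carbon, which the steric difference between the CH2 and the chain-bearing CH of a monosubstituted oxirane secures for a bulky tertiary carbanion. The isolated Z alkene and the dioxolane are inert to the organolithium at low temperature, and the ketal oxygens sit one carbon too far from the carbanion for β-elimination.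

Step 7
Reactants: 12 (2R,16Z)-1-{2-[(2-methyl-1,3-dioxolan-2-yl)methyl]-1,3-dithian-2-yl}pentacos-16-en-2-ol
Product: 13 (4R,18Z)-4-hydroxy-1-(2-methyl-1,3-dioxolan-2-yl)heptacos-18-en-2-one
Conditions: MeI (excess), CaCO3, MeCN/THF/H2O, 40 °C
Reagents that add atoms: water, O
Why: Alkylative dethioacetalisation: S-methylation turns each sulfur in turn into a leaving group, water captures the thionium ion and the C4 ketone is released, while CaCO3 neutralises the HI formed so that the dioxolane, the secondary alcohol and the Z alkene should be left alone.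

Step 8
Reactants: 13 (4R,18Z)-4-hydroxy-1-(2-methyl-1,3-dioxolan-2-yl)heptacos-18-en-2-one
Product: 15 (2R)-6-methyl-2-[(14Z)-tricos-14-en-1-yl]-2,3-dihydro-4H-pyran-4-one, via hydroxy diketone 14 (not isolated)
Conditions: TsOH·H2O (cat.), acetone/THF/H2O, rt → 40 °C
Reagents that add atoms: none
Why: Acid hydrolysis of the dioxolane frees the C6 ketone, the C2 hydroxyl adds to it to give a six-membered hemiketal, and loss of water gives the conjugated vinylogous ester (cyclodehydration of a δ-hydroxy-β-diketone); the C2–O bond is never broken, so the R configuration should be retained.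

**Compound list**

1 | (13Z)-docos-13-en-1-ol (erucyl alcohol) | CCCCCCCC/C=C\CCCCCCCCCCCCO | starting material
2 | (13Z)-1-bromodocos-13-ene | CCCCCCCC/C=C\CCCCCCCCCCCCBr | intermediate
3 | (R)-epichlorohydrin, (2R)-2-(chloromethyl)oxirane | ClC[C@H]1CO1 | starting material
4 | [(13Z)-docos-13-en-1-yl]magnesium bromide | CCCCCCCC/C=C\CCCCCCCCCCCC[Mg]Br | intermediate
5 | (2R,16Z)-1-chloropentacos-16-en-2-ol | CCCCCCCC/C=C\CCCCCCCCCCCCC[C@@H](O)CCl | intermediate
6 | (2R)-2-[(14Z)-tricos-14-en-1-yl]oxirane | CCCCCCCC/C=C\CCCCCCCCCCCCC[C@@H]1CO1 | intermediate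
7 | but-3-yn-2-one | CC(=O)C#C | starting material
8 | propane-1,3-dithiol | SCCCS | starting material
9 | 1-(1,3-dithian-2-yl)propan-2-one | CC(=O)CC1SCCCS1 | intermediate
10 | 2-[(2-methyl-1,3-dioxolan-2-yl)methyl]-1,3-dithiane | CC1(CC2SCCCS2)OCCO1 | intermediate
11 | 2-lithio-2-[(2-methyl-1,3-dioxolan-2-yl)methyl]-1,3-dithiane | [Li]C1(CC2(C)OCCO2)SCCCS1 | intermediate
12 | (2R,16Z)-1-{2-[(2-methyl-1,3-dioxolan-2-yl)methyl]-1,3-dithian-2-yl}pentacos-16-en-2-ol | CCCCCCCC/C=C\CCCCCCCCCCCCC[C@@H](O)CC1(CC2(C)OCCO2)SCCCS1 | intermediate
13 | (4R,18Z)-4-hydroxy-1-(2-methyl-1,3-dioxolan-2-yl)heptacos-18-en-2-one | CCCCCCCC/C=C\CCCCCCCCCCCCC[C@@H](O)CC(=O)CC1(C)OCCO1 | intermediate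
14 | (6R,20Z)-6-hydroxynonacos-20-ene-2,4-dione | CCCCCCCC/C=C\CCCCCCCCCCCCC[C@@H](O)CC(=O)CC(C)=O | intermediate
15 | (2R)-6-methyl-2-[(14Z)-tricos-14-en-1-yl]-2,3-dihydro-4H-pyran-4-one | CCCCCCCC/C=C\CCCCCCCCCCCCC[C@@H]1CC(=O)C=C(C)O1 | target

**Step count**

Total: 8 steps. Longest linear sequence: 6 steps (1, 2, 3, 6, 7, 8); the dithiane branch (steps 4 and 5) joins at step 6.

**Steps most likely to fail**

Step 6. Metalation of 10 may be incomplete, or the hindered tertiary carbanion may attack slowly, which leaves time for base-induced isomerisation of the epoxide to an allylic alcohol. The fallback sets out from 6 and comes back at 14. It is a three-component silyl-dithiane linchpin coupling. 2-(tert-Butyldimethylsilyl)-1,3-dithiane is lithiated (t-BuLi, Et2O, −78 → −45 °C) and opens 6 at its CH2. Addition of HMPA in THF then triggers a 1,4-Brook rearrangement that moves the silyl group from carbon to the new alkoxide and regenerates a dithiane carbanion. That carbanion opens racemic 2-methyloxirane, used in excess, to give 1-{2-[(2R,16Z)-2-{[tert-butyl(dimethyl)silyl]oxy}pentacos-16-en-1-yl]-1,3-dithian-2-yl}propan-2-ol F1 as a mixture of carbinol epimers. Parikh–Doering oxidation (SO3·pyridine, DMSO, Et3N) should give 1-{2-[(2R,16Z)-2-{[tert-butyl(dimethyl)silyl]oxy}pentacos-16-en-1-yl]-1,3-dithian-2-yl}propan-2-one F2. MeI and CaCO3 in aqueous MeCN/THF should then give (6R,20Z)-6-{[tert-butyl(dimethyl)silyl]oxy}nonacos-20-ene-2,4-dione F3. Aqueous HF in MeCN/THF removes the silyl ether and delivers 14, which closes to 15 under the acid of step 8. The valuable epoxide then meets only the well-behaved silyl dithiane anion, and the slower second opening falls on a cheap epoxide in excess.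

Step 8. The acyclic β-hydroxy ketone may lose water across C2–C3 before the ring closes, or the product may open and re-close under acid (retro-oxa-Michael), which would erode the C2 configuration. The fallback sets out from 12 and comes back at 15; it closes the ring before the C4 carbonyl exists. TsOH·H2O (cat.) in MeOH/THF exchanges the dioxolane while the dithiane still masks C4, and the C2 hydroxyl captures the C6 oxocarbenium ion to give the cyclic methyl ketal (10R)-8-methoxy-8-methyl-10-[(14Z)-tricos-14-en-1-yl]-9-oxa-1,5-dithiaspiro[5.5]undecane F4. MeI and CaCO3 in aqueous MeCN/THF then remove the dithiane to give (6R)-2-methoxy-2-methyl-6-[(14Z)-tricos-14-en-1-yl]oxan-4-one F5. PPTS in warm benzene eliminates methanol through the C6 oxocarbenium ion (loss of a C5 proton) to give 15. This order also answers trouble in step 7, because the dithiane is then cleaved from a substrate with neither a free hydroxyl nor a dioxolane.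

Step 4. But-3-yn-2-one may polymerise under thiolate and methoxide, or the mono-adduct may be captured by a second ynone or dithiol molecule instead of closing to the dithiane. The fallback sets out from 8 and comes back at 9. Commercial 4,4-dimethoxybutan-2-one (CC(=O)CC(OC)OC) is treated with 8 and BF3·OEt2 in CH2Cl2 at −20 → 0 °C. This Lewis-acid transthioacetalisation should convert the dimethyl acetal, which ionises far more readily than the ketone is attacked, into 9 directly with one equivalent of dithiol.

**Further compounds**

F1 | step 6 | 1-{2-[(2R,16Z)-2-{[tert-butyl(dimethyl)silyl]oxy}pentacos-16-en-1-yl]-1,3-dithian-2-yl}propan-2-ol (carbinol epimers) | CCCCCCCC/C=C\CCCCCCCCCCCCC[C@@H](O[Si](C)(C)C(C)(C)C)CC1(CC(C)O)SCCCS1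
F2 | step 6 | 1-{2-[(2R,16Z)-2-{[tert-butyl(dimethyl)silyl]oxy}pentacos-16-en-1-yl]-1,3-dithian-2-yl}propan-2-one | CCCCCCCC/C=C\CCCCCCCCCCCCC[C@@H](O[Si](C)(C)C(C)(C)C)CC1(CC(C)=O)SCCCS1
F3 | step 6 | (6R,20Z)-6-{[tert-butyl(dimethyl)silyl]oxy}nonacos-20-ene-2,4-dione | CCCCCCCC/C=C\CCCCCCCCCCCCC[C@@H](O[Si](C)(C)C(C)(C)C)CC(=O)CC(C)=O
F4 | step 8 | (10R)-8-methoxy-8-methyl-10-[(14Z)-tricos-14-en-1-yl]-9-oxa-1,5-dithiaspiro[5.5]undecane (C8 epimers) | CCCCCCCC/C=C\CCCCCCCCCCCCC[C@@H]1CC2(CC(C)(OC)O1)SCCCS2
F5 | step 8 | (6R)-2-methoxy-2-methyl-6-[(14Z)-tricos-14-en-1-yl]oxan-4-one (C2 epimers) | CCCCCCCC/C=C\CCCCCCCCCCCCC[C@@H]1CC(=O)CC(C)(OC)O1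
F0 | step 4 | none | none
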